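The route rests on reading the 5,6-dihydro-2H-pyran-2-one ring (O1, C2 carbonyl, C3=C4, C5, C6) as the oxidised adduct of a hetero-Diels–Alder reaction. An achiral enal carrying the complete acetoxymethyl-octadienyl side chain is the heterodienophile; an achiral 1-methoxy-1,3-diene bearing the 4-methylpent-3-enyl group at its own C2 is the diene. One chromium-catalysed [4+2] step joins C5 to C6 and O1 to C2, closes the ring, sets the only stereocentre (C6, R) and leaves the C3=C4 double bond where the lactone needs it. Oxidation of the methyl acetal carbon to the carbonyl and loss of one silyl group finish the synthesis.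

Key step: step 9

Remarks on the chemistry:
- Ring atoms are numbered as in the lactone throughout: O1, C2 (carbonyl or acetal carbon), C3, C4, C5, C6.
- Assumption: nerol, 2-methylidenepropane-1,3-diol, methyl (E)-but-2-enoate and 5-bromo-2-methylpent-2-ene are commercial.
- Assumption: the sense of induction in step 9 is assigned by analogy with this catalyst class and 1-methoxybuta-1,3-diene. If a trial should give the 6S adduct, the ligand from (1S,2R)-1-aminoindan-2-ol is used instead.

Step 1
Reactants: 1 nerol
Product: 2 tert-butyl{[(2Z)-3,7-dimethylocta-2,6-dien-1-yl]oxy}dimethylsilane (neryl TBS ether)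
Conditions: TBSCl, imidazole, DMF, 0 °C to room temperature
Reagents that add atoms: tert-butyldimethylsilyl chloride, CC(C)(C)[Si](C)(C)Cl
Why: Standard silyl ether formation on the primary allylic alcohol masks it through the metathesis, cycloaddition and chromium oxidation steps and is removable at the end without touching the acetate.

Step 2
Reactants: 3 2-methylidenepropane-1,3-diol
Product: 5 2-(hydroxymethyl)prop-2-en-1-yl acetate, via cyclic orthoester 4 (not isolated)
Conditions: MeC(OMe)3, pyridinium p-toluenesulfonate (cat.), CH2Cl2, room temperature; then H2O–AcOH, room temperature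
Reagents that add atoms: trimethyl orthoacetate, CC(OC)(OC)OC; water, O
Why: Acid-catalysed transorthoesterification gives the six-membered cyclic orthoester, whose hydrolysis can open only once, so the symmetric diol becomes the monoacetate without a statistical mixture (orthoester monoacylation of a diol).

Step 3
Reactants: 5 2-(hydroxymethyl)prop-2-en-1-yl acetate
Product: 6 2-formylprop-2-en-1-yl acetate
Conditions: MnO2 (activated, excess), CH2Cl2, room temperature
Reagents that add atoms: none
Why: MnO2 oxidises the allylic primary alcohol selectively to the enal (allylic alcohol oxidation) and leaves the ester alone.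

Step 4
Reactants: 2 neryl TBS ether; 6 2-formylprop-2-en-1-yl acetate
Product: 7 (2E,6Z)-8-[(tert-butyldimethylsilyl)oxy]-2-formyl-6-methylocta-2,6-dien-1-yl acetate
Conditions: second-generation Hoveyda–Grubbs catalyst, RuCl2(H2IMes)(=CH-C6H4-2-OiPr) (5 mol%), 6 (3 equiv), CH2Cl2, 40 °C, slow argon purge
Reagents that add atoms: none
Why: Olefin cross-metathesis of the terminal isopropylidene group of 2 with the 2-substituted acrolein 6 is driven by loss of 2-methylpropene, spares the more hindered alkene next to the silyloxy group, and should give the thermodynamically preferred E enal (formyl group trans to the chain), as 2-methylacrolein does with prenyl-type alkenes.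

Step 5
Reactants: 8 methyl (E)-but-2-enoate; 9 5-bromo-2-methylpent-2-ene
Product: 10 methyl 2-(4-methylpent-3-en-1-yl)but-3-enoate (racemic)
Conditions: LiN(iPr)2, DMPU, THF, −78 °C; then 9, −78 to 0 °C
Reagents that add atoms: none
Why: Deprotonation at the γ-methyl group gives the lithium dienolate, which is alkylated at the α-carbon (deconjugative α-alkylation of a crotonate); the new stereocentre is racemic and is erased in step 6.

Step 6
Reactants: 10 methyl 2-(4-methylpent-3-en-1-yl)but-3-enoate
Product: 12 (2E)-2-(4-methylpent-3-en-1-yl)but-2-enal, via but-3-enal isomer 11 (not isolated)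
Conditions: i-Bu2AlH (1.05 equiv), CH2Cl2, −78 °C; aqueous KNaC4H4O6 (potassium sodium tartrate) work-up; then DBU (0.1 equiv), CH2Cl2, room temperature
Reagents that add atoms: none
Why: Low-temperature i-Bu2AlH reduction stops at the aldehyde through the stable aluminium hemiacetal (partial ester reduction), and catalytic DBU then moves the double bond into conjugation to give the more stable E enal, removing the α-stereocentre.

Step 7
Reactants: 12 (2E)-2-(4-methylpent-3-en-1-yl)but-2-enal
Product: 13 (2E)-1,1-dimethoxy-2-(4-methylpent-3-en-1-yl)but-2-ene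
Conditions: HC(OMe)3, MeOH, pyridinium p-toluenesulfonate (cat.), room temperature
Reagents that add atoms: trimethyl orthoformate, COC(OC)OC
Why: Acid-catalysed acetalisation with the orthoformate as water scavenger converts the enal into its dimethyl acetal, the mild catalyst avoiding conjugate addition of methanol and leaving the trisubstituted alkenes untouched.

Step 8
Reactants: 13 (2E)-1,1-dimethoxy-2-(4-methylpent-3-en-1-yl)but-2-ene
Product: 14 (1E)-1-methoxy-2-(4-methylpent-3-en-1-yl)buta-1,3-diene
Conditions: TMSOTf (1.1 equiv), iPr2NEt (1.5 equiv), CH2Cl2, −20 °C to room temperature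
Reagents that add atoms: none
Why: TMSOTf ionises the acetal to the s-trans alkenyl oxocarbenium ion and the hindered amine removes a proton from the γ-methyl group (Lewis acid–amine acetal-to-enol-ether elimination, here a 1,4-elimination), which should give the 1E diene; any 1Z isomer cannot reach a reactive s-cis conformation and is a spectator in step 9.

Step 9
Reactants: 7 (2E,6Z)-8-[(tert-butyldimethylsilyl)oxy]-2-formyl-6-methylocta-2,6-dien-1-yl acetate; 14 (1E)-1-methoxy-2-(4-methylpent-3-en-1-yl)buta-1,3-diene
Product: 15 (2E,6Z)-8-[(tert-butyldimethylsilyl)oxy]-2-[(2R,6S)-6-methoxy-5-(4-methylpent-3-en-1-yl)-3,6-dihydro-2H-pyran-2-yl]-6-methylocta-2,6-dien-1-yl acetate (side chain and methoxy group cis)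
Conditions: (C27H29NO2)CrCl (5 mol%; chromium chloride complex of the tridentate Schiff base from 3-(1-adamantyl)-2-hydroxy-5-methylbenzaldehyde and (1R,2S)-1-aminoindan-2-ol, trivalent chromium), 14 (2 equiv), 4 Å molecular sieves, minimal tert-butyl methyl ether, room temperature
Reagents that add atoms: none
Why: The Lewis-acidic chromium centre binds the aldehyde oxygen of 7, and the 4π system of 14 adds across C=O in a concerted, asynchronous [4+2] hetero-Diels–Alder reaction in which the diene CH2 terminus bonds to the carbonyl carbon (the C5–C6 bond) while the carbonyl oxygen bonds to the methoxy-bearing carbon (O1–C2). The closest known reaction is the hetero-Diels–Alder reaction of 1-methoxybuta-1,3-diene with conjugated aldehydes under the same chromium catalyst class. The six-membered dihydropyran ring is closed in the [4+2] mode, both ring bonds forming in the same step. C6 is set by the chiral catalyst, which should block the Si face of the bound aldehyde so that the diene adds to the Re face (6R in lactone numbering); the acetal carbon follows from the endo transition state (cis to the C6 substituent) and is erased in step 10. The step needs regioselectivity, secured by the methoxy group that makes the remote CH2 terminus the nucleophilic end, and chemoselectivity for C=O over the enal C=C, secured by the trisubstituted, α-branched alkene of 7 being a poor carbon dienophile.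

Step 10
Reactants: 15 the cis 2-methoxy-dihydropyran adduct
Product: 16 (2E,6Z)-8-[(tert-butyldimethylsilyl)oxy]-6-methyl-2-[(2R)-5-(4-methylpent-3-en-1-yl)-6-oxo-3,6-dihydro-2H-pyran-2-yl]octa-2,6-dien-1-yl acetate
Conditions: pyridinium chlorochromate, [C5H5NH][CrO3Cl] (3 equiv), Celite, CH2Cl2, room temperature
Reagents that add atoms: pyridinium chlorochromate, [O-][Cr](=O)(=O)Cl.c1cc[nH+]cc1
Why: The chromium oxidant converts the allylic cyclic methyl acetal directly into the α,β-unsaturated δ-lactone (oxidation of a 2-alkoxy-5,6-dihydro-2H-pyran by ionisation to the cyclic oxocarbenium ion, chromate ester formation and elimination), which removes the acetal stereocentre and leaves C6, the silyl ether and the acetate untouched.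

Step 11
Reactants: 16 the silyl-protected lactone
Product: 17 (2E,6Z)-8-hydroxy-6-methyl-2-[(2R)-5-(4-methylpent-3-en-1-yl)-6-oxo-3,6-dihydro-2H-pyran-2-yl]octa-2,6-dien-1-yl acetate (CNP0179839.1)
Conditions: HF·pyridine, pyridine, THF, 0 °C to room temperature
Reagents that add atoms: none
Why: Buffered fluoride cleaves the primary tert-butyldimethylsilyl ether (desilylation) under conditions that should neither hydrolyse the acetate or the lactone nor add to the unsaturated lactone, so C6 stays R.

Compound list
1 | nerol, (2Z)-3,7-dimethylocta-2,6-dien-1-ol | CC(C)=CCC/C(C)=C\CO | starting material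
2 | tert-butyl{[(2Z)-3,7-dimethylocta-2,6-dien-1-yl]oxy}dimethylsilane | CC(C)=CCC/C(C)=C\CO[Si](C)(C)C(C)(C)C | intermediate
3 | 2-methylidenepropane-1,3-diol | C=C(CO)CO | starting material
4 | 2-methoxy-2-methyl-5-methylidene-1,3-dioxane (cyclic orthoester) | COC1(C)OCC(=C)CO1 | intermediate (not isolated)
5 | 2-(hydroxymethyl)prop-2-en-1-yl acetate | CC(=O)OCC(=C)CO | intermediate
6 | 2-formylprop-2-en-1-yl acetate | CC(=O)OCC(=C)C=O | intermediate
7 | (2E,6Z)-8-[(tert-butyldimethylsilyl)oxy]-2-formyl-6-methylocta-2,6-dien-1-yl acetate | CC(=O)OC/C(C=O)=C\CC/C(C)=C\CO[Si](C)(C)C(C)(C)C | intermediate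
8 | methyl (E)-but-2-enoate | C/C=C/C(=O)OC | starting material
9 | 5-bromo-2-methylpent-2-ene | CC(C)=CCCBr | starting material
10 | methyl 2-(4-methylpent-3-en-1-yl)but-3-enoate (racemic) | C=CC(CCC=C(C)C)C(=O)OC | intermediate
11 | 2-(4-methylpent-3-en-1-yl)but-3-enal (racemic) | C=CC(CCC=C(C)C)C=O | intermediate (not isolated)
12 | (2E)-2-(4-methylpent-3-en-1-yl)but-2-enal | C/C=C(/C=O)CCC=C(C)C | intermediate
13 | (2E)-1,1-dimethoxy-2-(4-methylpent-3-en-1-yl)but-2-ene | C/C=C(/C(OC)OC)CCC=C(C)C | intermediate
14 | (1E)-1-methoxy-2-(4-methylpent-3-en-1-yl)buta-1,3-diene | CO/C=C(/C=C)CCC=C(C)C | intermediate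
15 | (2E,6Z)-8-[(tert-butyldimethylsilyl)oxy]-2-[(2R,6S)-6-methoxy-5-(4-methylpent-3-en-1-yl)-3,6-dihydro-2H-pyran-2-yl]-6-methylocta-2,6-dien-1-yl acetate | CC(=O)OC/C(=C\CC/C(C)=C\CO[Si](C)(C)C(C)(C)C)[C@H]1CC=C(CCC=C(C)C)[C@@H](OC)O1 | intermediate
16 | (2E,6Z)-8-[(tert-butyldimethylsilyl)oxy]-6-methyl-2-[(2R)-5-(4-methylpent-3-en-1-yl)-6-oxo-3,6-dihydro-2H-pyran-2-yl]octa-2,6-dien-1-yl acetate | CC(=O)OC/C(=C\CC/C(C)=C\CO[Si](C)(C)C(C)(C)C)[C@H]1CC=C(CCC=C(C)C)C(=O)O1 | intermediate
17 | (2E,6Z)-8-hydroxy-6-methyl-2-[(2R)-5-(4-methylpent-3-en-1-yl)-6-oxo-3,6-dihydro-2H-pyran-2-yl]octa-2,6-dien-1-yl acetate | CC(=O)OC/C(=C\CC/C(C)=C\CO)[C@H]1CC=C(CCC=C(C)C)C(=O)O1 | target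

Total step count: 11
Longest linear sequence: 7 steps (steps 5, 6, 7, 8, 9, 10, 11, from methyl (E)-but-2-enoate)

Steps most likely to fail

1. Step 9. The α-branched enal may be too weak a heterodienophile for a mono-oxygenated diene, its C=C bond may react as a carbon dienophile, or the catalyst may discriminate the aldehyde faces poorly. The fallback sets out from 7 (with 9 for the acid partner) and comes back to the route at 16. Asymmetric allylboration of 7 with the enantiomer of B-allyldiisopinocampheylborane that attacks the Re face (−78 °C, ethanolamine work-up) would give (2E,6Z)-8-[(tert-butyldimethylsilyl)oxy]-2-[(1R)-1-hydroxybut-3-en-1-yl]-6-methylocta-2,6-dien-1-yl acetate F1. Separately, 9 would alkylate diethyl malonate (NaH, THF) to diethyl 2-(4-methylpent-3-en-1-yl)propanedioate F2. Saponification (KOH) would give 2-(4-methylpent-3-en-1-yl)propanedioic acid F3, and Mannich-type decarboxylative methylenation (paraformaldehyde, Et2NH) would give 6-methyl-2-methylidenehept-5-enoic acid F4. Esterification of F1 with F4 (DCC, DMAP) would give the diene ester (1R)-1-[(2E,6Z)-1-acetoxy-8-[(tert-butyldimethylsilyl)oxy]-6-methylocta-2,6-dien-2-yl]but-3-en-1-yl 6-methyl-2-methylidenehept-5-enoate F5. Ring-closing metathesis with the second-generation Grubbs catalyst, RuCl2(H2IMes)(PCy3)(=CHPh), would then close C3=C4 and give 16.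

2. Step 4. The trisubstituted alkene and the electron-poor 1,1-disubstituted partner may fail to cross-couple, or the geometry of the new double bond may not be controlled. The fallback sets out from 2 and comes back to the route at 7. Regioselective epoxidation of the terminal alkene (mCPBA, CH2Cl2, 0 °C) would give tert-butyl{[(2Z)-5-(3,3-dimethyloxiran-2-yl)-3-methylpent-2-en-1-yl]oxy}dimethylsilane F6. Cleavage with H5IO6 would give (4Z)-6-[(tert-butyldimethylsilyl)oxy]-4-methylhex-4-enal F7. Addition of 2-lithio-3,3-diethoxyprop-1-ene (from 2-bromo-3,3-diethoxyprop-1-ene and t-BuLi) with an Ac2O quench would give (6Z)-8-[(tert-butyldimethylsilyl)oxy]-1,1-diethoxy-6-methyl-2-methylideneoct-6-en-3-yl acetate F8. Mild acetal hydrolysis (oxalic acid on wet silica gel) would give (6Z)-8-[(tert-butyldimethylsilyl)oxy]-6-methyl-2-methylidene-1-oxooct-6-en-3-yl acetate F9. A DABCO-catalysed 1,3-acetoxy transposition (SN2' then SN2') would move the double bond into the conjugated, thermodynamically preferred E position and give 7.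

3. Step 8. The ionic elimination may give a mixture of enol ether geometries, or the cationic intermediate may be captured by the electron-rich diene as it forms (oligomerisation). The fallback sets out from 9 and comes back to the route at 14. Magnesium in THF would convert 9 into (4-methylpent-3-en-1-yl)magnesium bromide F10. Addition to acrolein would give 7-methylocta-1,6-dien-3-ol F11, and oxidation with Dess–Martin periodinane would give 7-methylocta-1,6-dien-3-one F12. Wittig methoxymethylenation (Ph3P=CHOMe from (methoxymethyl)triphenylphosphonium chloride and KOtBu) would give 14 together with its 1Z isomer, which is left behind in step 9.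

Further compounds
F1 | step 9 | (2E,6Z)-8-[(tert-butyldimethylsilyl)oxy]-2-[(1R)-1-hydroxybut-3-en-1-yl]-6-methylocta-2,6-dien-1-yl acetate | CC(=O)OC/C(=C\CC/C(C)=C\CO[Si](C)(C)C(C)(C)C)[C@H](O)CC=C
F2 | step 9 | diethyl 2-(4-methylpent-3-en-1-yl)propanedioate | CCOC(=O)C(CCC=C(C)C)C(=O)OCC
F3 | step 9 | 2-(4-methylpent-3-en-1-yl)propanedioic acid | OC(=O)C(CCC=C(C)C)C(=O)O
F4 | step 9 | 6-methyl-2-methylidenehept-5-enoic acid | C=C(CCC=C(C)C)C(=O)O
F5 | step 9 | (1R)-1-[(2E,6Z)-1-acetoxy-8-[(tert-butyldimethylsilyl)oxy]-6-methylocta-2,6-dien-2-yl]but-3-en-1-yl 6-methyl-2-methylidenehept-5-enoate | CC(=O)OC/C(=C\CC/C(C)=C\CO[Si](C)(C)C(C)(C)C)[C@H](OC(=O)C(=C)CCC=C(C)C)CC=C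
F6 | step 4 | tert-butyl{[(2Z)-5-(3,3-dimethyloxiran-2-yl)-3-methylpent-2-en-1-yl]oxy}dimethylsilane (racemic) | CC1(C)OC1CC/C(C)=C\CO[Si](C)(C)C(C)(C)C
F7 | step 4 | (4Z)-6-[(tert-butyldimethylsilyl)oxy]-4-methylhex-4-enal | O=CCC/C(C)=C\CO[Si](C)(C)C(C)(C)C
F8 | step 4 | (6Z)-8-[(tert-butyldimethylsilyl)oxy]-1,1-diethoxy-6-methyl-2-methylideneoct-6-en-3-yl acetate (racemic) | CCOC(OCC)C(=C)C(OC(C)=O)CC/C(C)=C\CO[Si](C)(C)C(C)(C)C
F9 | step 4 | (6Z)-8-[(tert-butyldimethylsilyl)oxy]-6-methyl-2-methylidene-1-oxooct-6-en-3-yl acetate (racemic) | CC(=O)OC(CC/C(C)=C\CO[Si](C)(C)C(C)(C)C)C(=C)C=O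
F10 | step 8 | (4-methylpent-3-en-1-yl)magnesium bromide | CC(C)=CCC[Mg]Br
F11 | step 8 | 7-methylocta-1,6-dien-3-ol (racemic) | C=CC(O)CCC=C(C)C
F12 | step 8 | 7-methylocta-1,6-dien-3-one | C=CC(=O)CCC=C(C)C
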